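The step to the second isomer has a larger constant than the step to the target, 5.6 × 10⁻⁴ /M/s against 3.4 × 10⁻⁴ /M/s, and both run on the same product of concentrations.

    substrate + coupling partner → target (k1 = 3.4 × 10⁻⁴ /M/s)
    substrate + coupling partner → isomer of the product (k2 = 8.6 × 10⁻⁵ /M/s)
    substrate + coupling partner → second isomer (k3 = 5.6 × 10⁻⁴ /M/s)
    coupling partner + target ⇌ idle adduct, settled at all times (K4 = 15 /M)
    coupling partner → decomposition product (k5 = 4.9 × 10⁻⁸ /s)

| setting | Monday's | Wednesday's | Friday's |
|---|---|---|---|
| substrate | 45 mM | 45 mM | 45 mM |
| coupling partner | 110 mM | 170 mM | 250 mM |
| time | 8.0 h | 8.0 h | 8.0 h |

- target is meant together with its idle adduct
- run time (Monday's): 8.0 h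

1. which of these there is most of at the end, counted by the substrate in it, Monday's (second isomer / isomer of the product / target / substrate)
2. which of these there is most of at the end, counted by the substrate in it, Wednesday's (second isomer / isomer of the product / target / substrate)
3. which of these there is most of at the end, counted by the substrate in it, Friday's (second isomer / isomer of the product / target / substrate)
4. amount of the one of these that there is most of at the end, in percent of the substrate charged, Monday's
5. amount of the one of these that there is most of at the end, in percent of the substrate charged, Wednesday's
6. amount of the one of these that there is most of at the end, in percent of the substrate charged, Friday's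

**Minutes.** The chair opened with that comparison: the coupling steps share one rate law, so the second isomer takes the same part of whatever substrate reacts, 56.8%, its fractional selectivity in this scheme.

The kineticist objected that a share is not a yield. Treating the substrate as pseudo-first-order at the charged level would leave 4.40% of it on Monday's, but free coupling partner falls during the run. She therefore counted its loss per substrate reacted: one for the coupling, plus the target's part, 34.5%, times the part of target held as idle adduct, taken at a free level of coupling charge minus substrate charge. On Monday's this gives 1.17. She set decomposition aside, its half-life of 160 d being far longer than the 8.0 h run.

She then named the floor: the fraction of the charged coupling partner free once the substrate is gone, one minus that loss times the ratio of charges, 52.1% on Monday's. With a and b the fractions of substrate and coupling partner left, b is the floor plus the remainder times a, and the rate law integrates in closed form. The logarithm of b/a grows as the clock, the summed constants times coupling charge, floor and time. So a is the floor divided by the exponential of the clock, less the remainder.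

On Monday's the clock reads 1.63, which leaves 11.3% substrate and puts the second isomer at 50.4%. Wednesday's floor of 67.6% leaves 2.62% and gives 55.3%. Friday's floor of 77.3% leaves 0.320% and gives 56.6%.

The forecast, holding that “The three coupling channels share the same kinetic order”, gave second isomer at 50.2% on Monday's, second isomer at 55.3% on Wednesday's and second isomer at 56.6% on Friday's.

The simulation gives second isomer at 50.3% with 11.4% substrate left on Monday's, second isomer at 55.3% with 2.62% on Wednesday's, and second isomer at 56.6% with 0.320% on Friday's.

In Monday's flask the substrate's half-life by the step to the second isomer read 4.0 h at 1.71 h, shorter than the 6.6 h by the step to the target, and at 8.00 h it had grown to 5.4 h with 58% of the coupling partner free. That part lies above the floor of 52.1%, and Monday's flask at 80.0 h reads 51.8% free coupling partner, 0.841 mM decomposition product and the second isomer at 56.8%.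

For the neighbour of Monday's with 190 mM of coupling partner, the floor is 70.7%, which leaves 1.57% substrate and puts the second isomer at 55.9%. The computed neighbour holds 1.57% substrate, and its second isomer stands at 55.9%.

The numbers of this flask were chosen freely; the flask was simulated.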